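The cooler delta flask ended higher than epsilon, with 54.4% of target against 46.0% at 4.00 d, though epsilon led at 0.833 d. Epsilon is the flask we are asked about.

all flasks: starting material 0.19 M; free catalyst 0.35 mol%
- epsilon: second substrate 1 equiv; temperature 35 °C; the very flask that is asked about, followed so far
- delta: second substrate 1 equiv; temperature 30 °C; run made earlier
- flask: second substrate 1.00 equiv; temperature 35 °C; time 4.0 d

- epsilon (time / d: target / %, starting material / %): 0.833: 33.1, 65.7; 1.67: 44.0, 54.1; 2.50: 42.8, 56.0; 3.00: 45.5, 55.1; 4.00: 46.0, 53.8
- delta (time / d: target / %, starting material / %): 0.833: 26.7, 70.2; 1.67: 42.8, 58.0; 2.50: 47.6, 50.9; 3.00: 51.7, 48.7; 4.00: 54.4, 48.4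

(standard deviation of a reading: 1 percentage point)

* target, in percent of the starting material first charged, at 4.0 d
* the remedy with the largest gain of target, or "none" below 2 percentage points (amber / violet / ochre / teal / none)
* target present, with what was taken out counted in, in percent of the starting material first charged, after amber
* target present, with what was taken out counted in, in percent of the starting material first charged, after teal

- removed target is counted in
- the analysis behind the earlier runs scatters by 1 percentage point, standard deviation
- additions bring no volume worth counting

- amber: change nothing and wait 30 h more
- violet: at 4.0 d take out 90% of the target then present, then wait 30 h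
- ochre: at 4.0 d raise the temperature by 20 K, then wait 30 h
- teal: at 4.0 d add free catalyst, 100% of the amount charged, then wait 30 h

Epsilon gained 11 percentage points between its first two readings, then 2 points over the rest, with 53.8% of starting material still there. We read this as a change of control, from turnover to catalyst lifetime. Suppose the catalyst dies at its own rate while its turnover follows the starting material, pseudo-first-order. Each charge then removes a fixed fraction of the starting material.

So we carry R, the natural logarithm of starting material charged over starting material left once the catalyst stops. In epsilon, R = 0.620, the reach of one catalyst charge. Delta reads 0.726. Both are readings and carry their scatter.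

Now the settings, by hand. We put target at 46.0% now.

- **Time (amber):** epsilon's last day added 0.5 points, inside the scatter of 1 point, so we expect no gain.
- **Removing target (violet):** R counts starting material left, and taking out target leaves that unchanged, so we expect no gain.
- **Temperature (ochre):** the warmer run had the shorter reach, and heat does not restore the catalyst, so we expect no gain.
- **Catalyst (teal):** an equal fresh charge has the same reach on what remains. Target becomes 71.1%, a gain of 25 points.

The forecast gives 45.6% now, violet as best, 45.8% after amber and 46% after teal, parting from our reckoning on the remedy, with the ground “The flask is at equilibrium, so waiting gains nothing.”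

The flask gives 46.3%, 46.4% after amber and 69.5% after teal, and the best remedy is teal.

| Remedy | Gain of target |
|---|---|
| amber | 0.037 points |
| violet | 0.037 points |
| ochre | 0.017 points |
| teal | 23 points |

    starting material + free catalyst ⇌ catalyst intermediate A (K = 2.60 M⁻¹, k = 5.90 M⁻¹ min⁻¹, Ea = 66.0 kJ mol⁻¹, ΔH = −36.0 kJ mol⁻¹)
    catalyst intermediate A → free catalyst + target (k = 0.710 min⁻¹, Ea = 86.0 kJ mol⁻¹)
    second substrate + free catalyst ⇌ catalyst intermediate B (K = 13.0 M⁻¹, k = 15.0 M⁻¹ min⁻¹, Ea = 49.0 kJ mol⁻¹, ΔH = −20.0 kJ mol⁻¹)
    catalyst intermediate B → free catalyst + second product (k = 1.70 min⁻¹, Ea = 80.0 kJ mol⁻¹)
    free catalyst → spent catalyst (k = 0.00150 min⁻¹, Ea = 90.0 kJ mol⁻¹)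
    (constants at 35 °C)

Two steps act together in this flask's stall, the passing of free catalyst into spent catalyst and the back reaction of catalyst intermediate A. Target at 4.00 d is 46.3%, against 99.2% in the run without the first and 92.7% in the run without the second. By 4.00 d, spent catalyst is 99.9% of the catalyst charged, so teal's fresh charge meets 53.7% of starting material, and R gave 71.1% against the flask's 69.5%. Scaled by loading, R gives 64.8% for the neighbour with 0.59 mol%, and that flask holds 65.0%.

The numbers in the tables were generated by integration with constants of no real substance, and the scatter is random.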